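**Retrosynthetic overview**
- Target ⇒ (Vilsmeier diformylation) the deformyl bridged ether ⇒ (acid-mediated 1,4-hydroalkoxylation, C2–O bond, oxepine ring closed last) a phenol tethered to a C10=C1–C2=C3 diene.
- Diene ⇒ dienyl triflate ⇒ C3 dienone: the C3 oxygen that makes C4 nucleophilic for the coupling is removed afterwards by 1,6-hydride addition, enolate triflation and formate reduction.
- Key late coupling (C4–C1′ bond, quaternary and benzylic stereocentres): C15 tricyclic silyl trienol ether + C13 aryl o-quinone methide, by hetero-Diels–Alder reaction.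
- Terpene half: a Pauson–Khand reaction closes the five- and seven-membered rings together on a cis-cyclopropane 1,8-enyne; the cyclopropane comes from an asymmetric Rh-catalysed intramolecular cyclopropanation of prenyl diazoacetate.
- Aryl half: resorcinol ⇒ C–H borylation/oxidation ⇒ ortho-formylation ⇒ isobutyl Grignard ⇒ O-Boc carbonate. Ring order: cyclopropane, then five + seven, then (transient chroman ketal), then oxepine.

Assumption and numbering: the SMILES defines the target; terpene carbons carry aromadendrane numbers (five-membered ring C1–C5; seven-membered ring C1, C5–C10; cyclopropane C6–C7–C11; C14 on C10, C15 on C4), C1′ is the benzylic carbon, and the target is (2R,4R,5R,6R,7R,1′S). CIP letters at one centre can differ between intermediates only because priorities change.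

**Step 1**
Reactants: 1 3-methylbut-2-en-1-ol (prenol); 2 bromoacetyl bromide
Product: 3 3-methylbut-2-en-1-yl bromoacetate
Conditions: NaHCO3, MeCN, 0 °C
Reagents that add atoms: none
Why: Acylation of the primary allylic alcohol by the acid bromide (nucleophilic acyl substitution), with bicarbonate taking up HBr so the prenyl ester is not ionised.

**Step 2**
Reactants: 3 3-methylbut-2-en-1-yl bromoacetate
Product: 4 3-methylbut-2-en-1-yl diazoacetate
Conditions: TsNHNHTs, DBU, THF, 0 °C
Reagents that add atoms: N,N′-ditosylhydrazine, Cc1ccc(cc1)S(=O)(=O)NNS(=O)(=O)c1ccc(C)cc1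
Why: Fukuyama-type diazoacetate synthesis: SN2 N-alkylation of the hydrazide by the bromoacetate, then base-induced loss of two sulfinates leaves the diazo ester.

**Step 3**
Reactants: 4 3-methylbut-2-en-1-yl diazoacetate
Product: 5 (1S,5R)-6,6-dimethyl-3-oxabicyclo[3.1.0]hexan-2-one
Conditions: Rh2(5S-MEPY)4 (dirhodium tetrakis[methyl (5S)-2-oxopyrrolidine-5-carboxylate], 1 mol%), CH2Cl2, 40 °C, slow addition of 4
Reagents that add atoms: none
Why: Doyle-type intramolecular carbenoid cyclopropanation; the chiral carboxamidate ligands set both ring stereocentres (C6 and C7 of the target) in high ee, and the tether allows only the cis fusion.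

**Step 4**
Reactants: 5 (1S,5R)-6,6-dimethyl-3-oxabicyclo[3.1.0]hexan-2-one
Product: 6 (1S,5R)-6,6-dimethyl-3-oxabicyclo[3.1.0]hexan-2-ol (anomer mixture)
Conditions: i-Bu2AlH, CH2Cl2, −78 °C
Reagents that add atoms: none
Why: Partial hydride reduction of the lactone stops at the tetrahedral aluminium alkoxide at low temperature and gives the lactol without touching the cyclopropane stereocentres.

**Step 5**
Reactants: 7 bromoethane
Product: 8 ethyl(triphenyl)phosphonium bromide
Conditions: PPh3, toluene, 100 °C (sealed tube)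
Reagents that add atoms: triphenylphosphine, c1ccc(cc1)P(c1ccccc1)c1ccccc1
Why: SN2 quaternisation of the phosphine by the primary bromide gives the Wittig salt that will supply C4 and C15.

**Step 6**
Reactants: 6 (1S,5R)-6,6-dimethyl-3-oxabicyclo[3.1.0]hexan-2-ol; 8 ethyl(triphenyl)phosphonium bromide
Product: 10 [(1R,3S)-2,2-dimethyl-3-[(1Z)-prop-1-en-1-yl]cyclopropyl]methanol, via ylide 9 (not isolated)
Conditions: 8, KN(SiMe3)2, THF, 0 °C; then 6, −78 °C → rt
Reagents that add atoms: none
Why: Wittig olefination of the lactol through its open hydroxy-aldehyde form with an unstabilised ylide gives the Z-propenyl group and keeps the cis cyclopropane; any E isomer is equally usable because this geometry is erased later.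

**Step 7**
Reactants: 10 [(1R,3S)-2,2-dimethyl-3-[(1Z)-prop-1-en-1-yl]cyclopropyl]methanol
Product: 11 (1R,3S)-1-(bromomethyl)-2,2-dimethyl-3-[(1Z)-prop-1-en-1-yl]cyclopropane
Conditions: CBr4, PPh3, CH2Cl2, −20 → 0 °C; used at once
Reagents that add atoms: tetrabromomethane, BrC(Br)(Br)Br
Why: Appel reaction (SN2 at the primary carbon of the alkoxyphosphonium salt) gives the bromide under non-ionising conditions, so the cyclopropylcarbinyl system does not rearrange.

**Step 8**
Reactants: 12 2-methylbut-3-yn-2-ol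
Product: 13 2-methylbut-1-en-3-yne
Conditions: Ac2O, TsOH·H2O (cat.), 60 → 110 °C, product distilled out (bp 32 °C)
Reagents that add atoms: none
Why: Acid-catalysed dehydration of the tertiary propargylic alcohol, driven by continuous distillation of the volatile enyne, which is best used fresh.

**Step 9**
Reactants: 11 (1R,3S)-1-(bromomethyl)-2,2-dimethyl-3-[(1Z)-prop-1-en-1-yl]cyclopropane; 13 2-methylbut-1-en-3-yne
Product: 15 (1R,3S)-2,2-dimethyl-1-(3-methylidenepent-4-yn-1-yl)-3-[(1Z)-prop-1-en-1-yl]cyclopropane, via dimetalated enyne 14 (not isolated)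
Conditions: 13, n-BuLi, KOt-Bu, THF–hexane, −78 → −20 °C; then 11, −78 → 0 °C; H2O
Reagents that add atoms: none
Why: Superbase dimetalation gives the acetylide/allyl dianion, whose more basic allylic carbon displaces the primary bromide by SN2 (C8–C9 bond), and the acetylide is reprotonated on work-up.

**Step 10**
Reactants: 15 (1R,3S)-2,2-dimethyl-1-(3-methylidenepent-4-yn-1-yl)-3-[(1Z)-prop-1-en-1-yl]cyclopropane
Product: 16 (5R,6R,7R)-aromadendra-1,10(14)-dien-3-one (C4 epimer mixture): cyclopentenone (C3=O, C1=C2) fused to a cycloheptane with exocyclic methylene at C10 and the cis gem-dimethylcyclopropane at C6–C7, H5 trans to H6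
Conditions: Co2(CO)8 (20 mol%), tetramethylthiourea (60 mol%), CO (1 atm), toluene, 70 °C
Reagents that add atoms: carbon monoxide, [C-]#[O+]
Why: Intramolecular Pauson–Khand [2+2+1] reaction in which the cis-cyclopropane holds alkyne and alkene close enough for seven-ring closure; C1 bonds to C5 with C4 turned away from the syn methyl of the cyclopropane (H5 trans to H6), and C5, being γ to the enone, can be equilibrated to this more stable epimer if needed.

**Step 11**
Reactants: 17 benzene-1,3-diol (resorcinol)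
Product: 18 1,3-bis(methoxymethoxy)benzene
Conditions: MOMCl, i-Pr2NEt, CH2Cl2, 0 °C → rt
Reagents that add atoms: chloromethyl methyl ether, COCCl
Why: Double O-alkylation (Williamson type) protects both phenols as acetals that survive base, Grignard, hydride and palladium steps and leave with acid at the end.

**Step 12**
Reactants: 18 1,3-bis(methoxymethoxy)benzene
Product: 19 2-[3,5-bis(methoxymethoxy)phenyl]-4,4,5,5-tetramethyl-1,3,2-dioxaborolane
Conditions: [Ir(OMe)(cod)]2 (1.5 mol%), 4,4′-di-tert-butyl-2,2′-bipyridine (3 mol%), B2pin2, hexane, 60 °C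
Reagents that add atoms: bis(pinacolato)diboron, CC1(C)OB(OC1(C)C)B1OC(C)(C)C(C)(C)O1
Why: Sterically controlled iridium-catalysed C–H borylation goes to the only ring position without an ortho substituent (C5).

**Step 13**
Reactants: 19 2-[3,5-bis(methoxymethoxy)phenyl]-4,4,5,5-tetramethyl-1,3,2-dioxaborolane
Product: 20 3,5-bis(methoxymethoxy)phenol
Conditions: H2O2, NaOH, THF–H2O, 0 °C
Reagents that add atoms: hydrogen peroxide, OO
Why: Oxidation of the aryl boronate (1,2-aryl shift from boron to oxygen, then hydrolysis) gives the differentiated phloroglucinol unit under conditions that leave the acetals intact.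

**Step 14**
Reactants: 20 3,5-bis(methoxymethoxy)phenol
Product: 21 2-hydroxy-4,6-bis(methoxymethoxy)benzaldehyde
Conditions: MgCl2, Et3N, (CH2O)n, MeCN, 80 °C
Reagents that add atoms: formaldehyde (as paraformaldehyde), C=O
Why: Casnati–Skattebøl ortho-formylation: the magnesium phenoxide delivers formaldehyde to an ortho carbon only (both are equivalent), and a second formaldehyde oxidises the benzylic alkoxide to the aldehyde.

**Step 15**
Reactants: 21 2-hydroxy-4,6-bis(methoxymethoxy)benzaldehyde; 22 isobutylmagnesium bromide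
Product: 23 2-(1-hydroxy-3-methylbutyl)-3,5-bis(methoxymethoxy)phenol (racemic)
Conditions: 22 (2.5 equiv), THF, −78 → 0 °C; NH4Cl (aq)
Reagents that add atoms: none
Why: Grignard 1,2-addition to the aldehyde after the first equivalent deprotonates the phenol; the carbinol centre is racemic on purpose because it becomes sp2 in the quinone methide.

**Step 16**
Reactants: 23 2-(1-hydroxy-3-methylbutyl)-3,5-bis(methoxymethoxy)phenol
Product: 24 tert-butyl 2-(1-hydroxy-3-methylbutyl)-3,5-bis(methoxymethoxy)phenyl carbonate (racemic)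
Conditions: Boc2O, i-Pr2NEt, DMAP (2 mol%), CH2Cl2, 0 °C
Reagents that add atoms: di-tert-butyl dicarbonate, CC(C)(C)OC(=O)OC(=O)OC(C)(C)C
Why: The phenol is acylated far faster than the hindered secondary alcohol, giving the Pettus-type o-quinone methide precursor, which is stable until its alkoxide is formed.

**Step 17**
Reactants: 16 (5R,6R,7R)-aromadendra-1,10(14)-dien-3-one; 24 tert-butyl 2-(1-hydroxy-3-methylbutyl)-3,5-bis(methoxymethoxy)phenyl carbonate
Product: 29 (4R,5S,6R,7R)-4-[(1R)-3-methyl-1-[2,4,6-tris(methoxymethoxy)phenyl]butyl]aromadendra-1,10(14)-dien-3-one, via silyl trienol ether 25 (not isolated), via o-quinone methide 26 (not isolated), via silyl ketal cycloadduct 27 (not isolated), via ammonium phenoxide 28 (not isolated)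
Conditions: 16, TBSOTf, Et3N, CH2Cl2, −78 → 0 °C, pentane filtration; then 24, t-BuMgCl, THF, −78 → 0 °C; then Bu4NF, 0 °C; MOMCl, i-Pr2NEt, rt
Reagents that add atoms: chloromethyl methyl ether, COCCl
Why: Kinetic α′-enolisation gives the cross-conjugated silyl trienol ether, the magnesium alkoxide of 24 triggers Boc migration and elimination to the o-quinone methide, and their inverse-demand hetero-Diels–Alder reaction joins C1′ to C4 on the face of H5 (anti to C6) with the silyloxy group endo to the E-quinone methide, which sets the quaternary C4 and the benzylic centre as in the target; fluoride then collapses the silyl ketal and the freed phenoxide is capped.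

**Step 18**
Reactants: 29 (4R,5S,6R,7R)-4-[(1R)-3-methyl-1-[2,4,6-tris(methoxymethoxy)phenyl]butyl]aromadendra-1,10(14)-dien-3-one
Product: 31 (4R,5S,6R,7R)-4-[(1S)-3-methyl-1-[2,4,6-tris(methoxymethoxy)phenyl]butyl]aromadendra-1(10),2-dien-3-yl trifluoromethanesulfonate, via lithium dienolate 30 (not isolated)
Conditions: LiBH(s-Bu)3, THF, −78 °C; then PhNTf2, −78 → 0 °C
Reagents that add atoms: N-phenylbis(trifluoromethanesulfonimide), O=S(=O)(N(c1ccccc1)S(=O)(=O)C(F)(F)F)C(F)(F)F
Why: The bulky hydride adds 1,6 to the unhindered exocyclic methylene (C1 is fully substituted and the carbonyl is neopentyl), giving one regiodefined extended dienolate with C14 now a methyl and the C1=C10 alkene in place, which is trapped on oxygen as the triflate.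

**Step 19**
Reactants: 31 (4R,5S,6R,7R)-4-[(1S)-3-methyl-1-[2,4,6-tris(methoxymethoxy)phenyl]butyl]aromadendra-1(10),2-dien-3-yl trifluoromethanesulfonate
Product: 32 (4R,5R,6R,7R)-4-[(1S)-3-methyl-1-[2,4,6-tris(methoxymethoxy)phenyl]butyl]aromadendra-1(10),2-diene
Conditions: Pd(OAc)2 (5 mol%), PPh3 (10 mol%), HCO2H, n-Bu3N, DMF, 60 °C
Reagents that add atoms: none
Why: Palladium-catalysed formate reduction of the enol triflate (oxidative addition to zerovalent palladium, formate decarboxylation, C–H reductive elimination) removes the C3 oxygen and leaves the C10=C1–C2=C3 diene.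

**Step 20**
Reactants: 32 (4R,5R,6R,7R)-4-[(1S)-3-methyl-1-[2,4,6-tris(methoxymethoxy)phenyl]butyl]aromadendra-1(10),2-diene
Product: 34 the target lacking both formyl groups, (2R,4R,5R,6R,7R,1′S): aryl ether oxygen on C2 and C1′ on C4 (bridged oxepine), C1=C10 alkene, two free phenols, via triphenol diene 33 (not isolated)
Conditions: HCl (1.25 M in MeOH), THF, 40 °C; concentrate; then camphorsulfonic acid (20 mol%), 4 Å MS, CH2Cl2, 0 °C → rt
Reagents that add atoms: none
Why: Acetal exchange frees the phenols, then protonation of the diene at its unsubstituted terminus C3 gives the C2–C1–C10 allyl cation, which an ortho phenol (the two are equivalent) traps at C2 from the only face it can reach, syn to C1′, setting C2 and closing the seven-membered ether (intramolecular 1,4-hydroalkoxylation).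

**Step 21**
Reactants: 34 deformyl bridged ether
Product: 35 target CNP0388405.1, (2R,4R,5R,6R,7R,1′S)
Conditions: POCl3, DMF, EtOAc, 0 °C → rt; then H2O, NaOAc, 50 °C
Reagents that add atoms: N,N-dimethylformamide, CN(C)C=O; water, O
Why: Double Vilsmeier–Haack formylation at the two free ring carbons, each flanked by two oxygens (as for phloroglucinol itself), followed by hydrolysis of the iminium salts to the two aldehydes.

**Compound list**
1 | 3-methylbut-2-en-1-ol | CC(C)=CCO | starting material
2 | bromoacetyl bromide | BrCC(Br)=O | starting material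
3 | 3-methylbut-2-en-1-yl bromoacetate | CC(C)=CCOC(=O)CBr | intermediate
4 | 3-methylbut-2-en-1-yl diazoacetate | CC(C)=CCOC(=O)C=[N+]=[N-] | intermediate
5 | (1S,5R)-6,6-dimethyl-3-oxabicyclo[3.1.0]hexan-2-one | O=C1[C@H]2[C@@H](CO1)C2(C)C | intermediate
6 | (1S,5R)-6,6-dimethyl-3-oxabicyclo[3.1.0]hexan-2-ol (anomers) | OC1[C@H]2[C@@H](CO1)C2(C)C | intermediate
7 | bromoethane | CCBr | starting material
8 | ethyl(triphenyl)phosphonium bromide | CC[P+](c1ccccc1)(c1ccccc1)c1ccccc1.[Br-] | intermediate
9 | ethylidene(triphenyl)phosphorane | CC=P(c1ccccc1)(c1ccccc1)c1ccccc1 | intermediate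
10 | [(1R,3S)-2,2-dimethyl-3-[(1Z)-prop-1-en-1-yl]cyclopropyl]methanol | C/C=C\[C@H]1[C@@H](CO)C1(C)C | intermediate
11 | (1R,3S)-1-(bromomethyl)-2,2-dimethyl-3-[(1Z)-prop-1-en-1-yl]cyclopropane | C/C=C\[C@H]1[C@@H](CBr)C1(C)C | intermediate
12 | 2-methylbut-3-yn-2-ol | CC(C)(O)C#C | starting material
13 | 2-methylbut-1-en-3-yne | CC(=C)C#C | intermediate
14 | dimetalated 2-methylbut-1-en-3-yne (acetylide/allyl dianion, Li and K counter-ions) | [Li+].[K+].[CH2-]C(=C)C#[C-] | intermediate
15 | (1R,3S)-2,2-dimethyl-1-(3-methylidenepent-4-yn-1-yl)-3-[(1Z)-prop-1-en-1-yl]cyclopropane | C/C=C\[C@H]1[C@@H](CCC(=C)C#C)C1(C)C | intermediate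
16 | (5R,6R,7R)-aromadendra-1,10(14)-dien-3-one (C4 epimers) | C=C1C2=CC(=O)C(C)[C@H]2[C@H]2[C@@H](CC1)C2(C)C | intermediate
17 | benzene-1,3-diol | Oc1cccc(O)c1 | starting material
18 | 1,3-bis(methoxymethoxy)benzene | COCOc1cccc(OCOC)c1 | intermediate
19 | 2-[3,5-bis(methoxymethoxy)phenyl]-4,4,5,5-tetramethyl-1,3,2-dioxaborolane | COCOc1cc(OCOC)cc(c1)B1OC(C)(C)C(C)(C)O1 | intermediate
20 | 3,5-bis(methoxymethoxy)phenol | COCOc1cc(O)cc(OCOC)c1 | intermediate
21 | 2-hydroxy-4,6-bis(methoxymethoxy)benzaldehyde | COCOc1cc(O)c(C=O)c(OCOC)c1 | intermediate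
22 | isobutylmagnesium bromide | CC(C)C[Mg]Br | starting material
23 | 2-(1-hydroxy-3-methylbutyl)-3,5-bis(methoxymethoxy)phenol (racemic) | COCOc1cc(O)c(C(O)CC(C)C)c(OCOC)c1 | intermediate
24 | tert-butyl 2-(1-hydroxy-3-methylbutyl)-3,5-bis(methoxymethoxy)phenyl carbonate (racemic) | COCOc1cc(OC(=O)OC(C)(C)C)c(C(O)CC(C)C)c(OCOC)c1 | intermediate
25 | (5S,6R,7R)-3-[tert-butyl(dimethyl)silyl]oxyaromadendra-1,3,10(14)-triene | C=C1C2=CC(O[Si](C)(C)C(C)(C)C)=C(C)[C@H]2[C@H]2[C@@H](CC1)C2(C)C | intermediate
26 | (6E)-3,5-bis(methoxymethoxy)-6-(3-methylbutylidene)cyclohexa-2,4-dien-1-one | CC(C)C/C=C1/C(=O)C=C(OCOC)C=C1OCOC | intermediate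
27 | silyl ketal cycloadduct (3R,4R,5S,6R,7R,1′R): 5,7-bis(methoxymethoxy)chroman fused across C3–C4 of the terpene; C3 bears the aryl oxygen and OTBS (cis to the C4 methyl), C4 bears CH3 and C1′, C1′ bears isobutyl | C=C1CC[C@@H]2[C@@H](C2(C)C)[C@H]2C1=C[C@]1(O[Si](C)(C)C(C)(C)C)Oc3cc(OCOC)cc(OCOC)c3[C@@H](CC(C)C)[C@]21C | intermediate
28 | tetrabutylammonium 3,5-bis(methoxymethoxy)-2-[(1R)-3-methyl-1-[(4R,5S,6R,7R)-3-oxoaromadendra-1,10(14)-dien-4-yl]butyl]phenolate | CCCC[N+](CCCC)(CCCC)CCCC.C=C1CC[C@@H]2[C@@H](C2(C)C)[C@H]2C1=CC(=O)[C@]2(C)[C@H](CC(C)C)c1c([O-])cc(OCOC)cc1OCOC | intermediate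
29 | (4R,5S,6R,7R)-4-[(1R)-3-methyl-1-[2,4,6-tris(methoxymethoxy)phenyl]butyl]aromadendra-1,10(14)-dien-3-one | C=C1CC[C@@H]2[C@@H](C2(C)C)[C@H]2C1=CC(=O)[C@]2(C)[C@H](CC(C)C)c1c(OCOC)cc(OCOC)cc1OCOC | intermediate
30 | lithium (4R,5S,6R,7R)-4-[(1S)-3-methyl-1-[2,4,6-tris(methoxymethoxy)phenyl]butyl]aromadendra-1(10),2-dien-3-olate | [Li+].CC1=C2[C@H]([C@H]3[C@@H](CC1)C3(C)C)[C@@](C)([C@H](CC(C)C)c1c(OCOC)cc(OCOC)cc1OCOC)C([O-])=C2 | intermediate
31 | (4R,5S,6R,7R)-4-[(1S)-3-methyl-1-[2,4,6-tris(methoxymethoxy)phenyl]butyl]aromadendra-1(10),2-dien-3-yl trifluoromethanesulfonate | CC1=C2[C@H]([C@H]3[C@@H](CC1)C3(C)C)[C@@](C)([C@H](CC(C)C)c1c(OCOC)cc(OCOC)cc1OCOC)C(OS(=O)(=O)C(F)(F)F)=C2 | intermediate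
32 | (4R,5R,6R,7R)-4-[(1S)-3-methyl-1-[2,4,6-tris(methoxymethoxy)phenyl]butyl]aromadendra-1(10),2-diene | CC1=C2[C@H]([C@H]3[C@@H](CC1)C3(C)C)[C@@](C)([C@H](CC(C)C)c1c(OCOC)cc(OCOC)cc1OCOC)C=C2 | intermediate
33 | 2-[(1S)-1-[(4R,5R,6R,7R)-aromadendra-1(10),2-dien-4-yl]-3-methylbutyl]benzene-1,3,5-triol | CC1=C2[C@H]([C@H]3[C@@H](CC1)C3(C)C)[C@@](C)([C@H](CC(C)C)c1c(O)cc(O)cc1O)C=C2 | intermediate
34 | deformyl target (2R,4R,5R,6R,7R,1′S): bridged aryl ether, oxygen on C2, C1′ on C4, two free phenols | CC1=C2[C@H]([C@H]3[C@@H](CC1)C3(C)C)[C@]1(C)C[C@H]2Oc2cc(O)cc(O)c2[C@H]1CC(C)C | intermediate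
35 | CNP0388405.1 (2R,4R,5R,6R,7R,1′S) | CC1=C2[C@H]([C@H]3[C@@H](CC1)C3(C)C)[C@]1(C)C[C@H]2Oc2c(C=O)c(O)c(C=O)c(O)c2[C@H]1CC(C)C | target

**Step count**
Total: 21 steps. Longest linear sequence: 13 steps (1, 2, 3, 4, 6, 7, 9, 10, 17, 18, 19, 20, 21). The aryl branch (steps 11–16), the phosphonium salt (step 5) and the enyne (step 8) run in parallel.

**Steps most likely to fail, with fallbacks**

Step 10 (one cyclocarbonylation has to close a seven-membered ring). The fallback sets out from 15 and comes back at 16, making the seven-membered ring by carbopalladation and the enone by a polar acylation. Markovnikov hydroiodination of the terminal alkyne (9-iodo-9-borabicyclo[3.3.1]nonane, then AcOH) gives the 2-iodo-1,3-diene (1R,3S)-1-(4-iodo-3-methylidenepent-4-en-1-yl)-2,2-dimethyl-3-[(1Z)-prop-1-en-1-yl]cyclopropane F1. A 7-exo Heck cyclisation under CO in MeOH (Pd(OAc)2, PPh3, Et3N) joins C1 to C5 and captures the alkylpalladium as methyl 2-[8,8-dimethyl-3,4-dimethylidenebicyclo[5.1.0]octan-2-yl]propanoate F2 (ring stereocentres as in 16). LiOH gives 2-[8,8-dimethyl-3,4-dimethylidenebicyclo[5.1.0]octan-2-yl]propanoic acid F3, and oxalyl chloride gives 2-[8,8-dimethyl-3,4-dimethylidenebicyclo[5.1.0]octan-2-yl]propanoyl chloride F4. SnCl4 at −78 °C then closes the cyclopentenone by acylation of the diene terminus C2 and loss of a proton, giving 16.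

Step 17 (a quaternary and a benzylic centre are made together; the C1′ configuration rests on the endo/E-quinone-methide model, and the silyloxycyclopentadiene is labile). The fallback sets out from 23 (with 16) and comes back at 29, replacing the cycloaddition by an SN1 alkylation with a fully protected benzyl cation. MOMCl/K2CO3 caps the phenol to give 3-methyl-1-[2,4,6-tris(methoxymethoxy)phenyl]butan-1-ol F5, and Ac2O/pyridine gives 3-methyl-1-[2,4,6-tris(methoxymethoxy)phenyl]butyl acetate F6. With catalytic ZnI2 in CH2Cl2 at −40 °C, F6 ionises to the trialkoxybenzyl cation, which alkylates silyl trienol ether 25 (made from 16 as in step 17) at C4 in a Mukaiyama-type reaction. This gives 29 directly, with no ketal stage and no free phenol; C1′ epimers, if both form, are separated at 29.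

Step 20 (the phenol must add at C2; protonation of the diene at C10 instead would lead to a six-membered ether at C3). The fallback sets out from 32 and comes back at 34, placing the oxygen at C2 before ring closure. 9-BBN adds only to the disubstituted ring alkene, with boron at C2 (away from the quaternary C4) on the face opposite the aryl-bearing branch; NaOH/H2O2 gives (2S,4R,5R,6R,7R)-4-[(1S)-3-methyl-1-[2,4,6-tris(methoxymethoxy)phenyl]butyl]aromadendr-1(10)-en-2-ol F7. HCl/MeOH removes the three MOM groups to give 2-[(1S)-1-[(2S,4R,5R,6R,7R)-2-hydroxyaromadendr-1(10)-en-4-yl]-3-methylbutyl]benzene-1,3,5-triol F8. Mitsunobu closure (PPh3, diisopropyl azodicarboxylate) forms the C2–O bond with inversion and gives 34; an alcohol at C2 can ionise only to the C2/C10 allyl cation, so the six-membered ether is excluded.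

**Further compounds**
F1 | step 10 | (1R,3S)-1-(4-iodo-3-methylidenepent-4-en-1-yl)-2,2-dimethyl-3-[(1Z)-prop-1-en-1-yl]cyclopropane | C/C=C\[C@H]1[C@@H](CCC(=C)C(I)=C)C1(C)C
F2 | step 10 | methyl 2-[8,8-dimethyl-3,4-dimethylidenebicyclo[5.1.0]octan-2-yl]propanoate (ring stereocentres as in 16) | COC(=O)C(C)[C@H]1[C@H]2[C@@H](CCC(=C)C1=C)C2(C)C
F3 | step 10 | 2-[8,8-dimethyl-3,4-dimethylidenebicyclo[5.1.0]octan-2-yl]propanoic acid | OC(=O)C(C)[C@H]1[C@H]2[C@@H](CCC(=C)C1=C)C2(C)C
F4 | step 10 | 2-[8,8-dimethyl-3,4-dimethylidenebicyclo[5.1.0]octan-2-yl]propanoyl chloride | ClC(=O)C(C)[C@H]1[C@H]2[C@@H](CCC(=C)C1=C)C2(C)C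
F5 | step 17 | 3-methyl-1-[2,4,6-tris(methoxymethoxy)phenyl]butan-1-ol (racemic) | COCOc1cc(OCOC)c(C(O)CC(C)C)c(OCOC)c1
F6 | step 17 | 3-methyl-1-[2,4,6-tris(methoxymethoxy)phenyl]butyl acetate (racemic) | COCOc1cc(OCOC)c(C(OC(C)=O)CC(C)C)c(OCOC)c1
F7 | step 20 | (2S,4R,5R,6R,7R)-4-[(1S)-3-methyl-1-[2,4,6-tris(methoxymethoxy)phenyl]butyl]aromadendr-1(10)-en-2-ol | CC1=C2[C@H]([C@H]3[C@@H](CC1)C3(C)C)[C@@](C)([C@H](CC(C)C)c1c(OCOC)cc(OCOC)cc1OCOC)C[C@@H]2O
F8 | step 20 | 2-[(1S)-1-[(2S,4R,5R,6R,7R)-2-hydroxyaromadendr-1(10)-en-4-yl]-3-methylbutyl]benzene-1,3,5-triol | CC1=C2[C@H]([C@H]3[C@@H](CC1)C3(C)C)[C@@](C)([C@H](CC(C)C)c1c(O)cc(O)cc1O)C[C@@H]2O
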